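## Structural features

The target is a fully substituted cyclobutane. C1 and C3 each carry a 4-methoxy-2-oxo-2H-pyran-6-yl ring (bound through pyranone C6), and C2 and C4 each carry a 4-hydroxyphenyl ring, all by C–C single bonds in a head-to-tail (truxillate-type) array. The four contiguous stereocentres have the substituents of C1 and C2 on one face and those of C3 and C4 on the other, so like groups are trans across the ring and every substituent has one cis and one trans neighbour. The molecule has a centre of inversion and is achiral, so only relative configuration has to be set. The fragile parts are the two 4-methoxy-2-pyranones (vinylogous esters that hydroxide, strong nucleophiles and BBr3 attack, with a vinylogously acidic cyclobutane C–H at C6), the free phenols, and the doubly benzylic cyclobutane, which can cyclorevert under light. The real difficulty is the up,up,down,down cyclobutane with alternating substituents, because a carbanion, radical or palladacycle at a ring carbon has no strong bias towards this pattern. The same pattern exists in the commercial cis,trans,cis dianhydride of cyclobutane-1,2,3,4-tetracarboxylic acid, whose four carboxyl carbons sit where the four ring-bound sp2 carbons of the target are. The key step exploits the aryl ipso carbons: each carbon bound to C2 or C4 is taken as C5 of a 2-pyranone, whose C3–C4–C5–C6 diene becomes four carbons of the benzene ring while a ketene acetal supplies the other two and puts its oxygen on the carbon bonded to C3, para to C5, without touching C1–C4.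

## Logic of the disconnections

25 to 24: the two phenolic O–H bonds are traced back to O–Si bonds. The phenols must be masked while the pyranone enols are methylated, since a free phenol would be methylated as well. Nothing is gained in skeleton, only in chemoselectivity. The forward step must remove silicon without opening the lactones or epimerising C1/C3, so fluoride has to be buffered.

24 to 23: the two enol O–CH3 bonds are cut. The hydroxypyranone ring is the direct product of a triketide-type lactonisation, so methylation belongs after ring formation. The forward step must alkylate O4 and not O2.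

23 to 21 (through 22): the O1–C2 lactone bonds of both pyranones are cut. Each heterocycle then reduces to a ketone on the cyclobutane and a masked acetoacetyl unit. The forward step is a neutral thermolysis and asks only that the ketone enol traps the acylketene faster than anything else does.

21 to 18 and two molecules of 19 (through 20): the two C–C bonds between the ring-bound carbonyl carbons and the methyl carbon of 19 are cut. Both pyranones thus come from the carboxyl groups on C1 and C3 and a commercial building block. The forward step needs γ-selective C-acylation on both arms and must not epimerise the carbons α to the acyl groups.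

18 to 16 to 15 to 14: only functional groups change (O–Si to O–H, aryl O–H to O–CH3, CO2H to CO2CH3, aryl C–H to C–Br). The order lets BBr3 act before any methoxypyranone exists and keeps silyl ethers away from hydroxide. The demands are that saponification leaves C1/C3 alone and that hydrogenolysis removes both bromines.

14 to 10 and two molecules of 11 (key step): in each benzene ring the bonds from the former C6 to the CH carbon and from the former C3 to the C–OMe carbon are cut, and CO2 is restored as the O1–C2 bridge. Both arenes reduce to lactones whose C5 is a former carboxyl carbon, and all four stereocentres become spectators. The atom bookkeeping gives the methoxy group para to the cyclobutane, and the structures of 9 and of the debrominated product are consistent, so nothing in the constitution needs correction. The weakness is reactivity: the bromine-free diene 9 has only a donor alkyl group at C5 and is a slow inverse-demand diene. The design is therefore improved by a removable bromine at C3 of each pyranone (10), which lowers the LUMO and reinforces the polarisation that sends the acetal carbon to C3.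

10 to 9: the two C3–Br bonds are cut. Bromine is cheap to put on and comes off in the same operation that saponifies the esters. The forward step must brominate C3 only, which the blocked C5 makes likely.

9 to 8 to 6 and two molecules of 7: the lactone C–O bonds are opened to the Z-configured methoxydienoate chains of 8, and the C=C bonds to the methoxymethylene carbons are then cut to a ketone and a one-carbon ylide. The pyranone reduces to an acyl carbon, a C3 chain and a C1 unit. The forward Wittig step must beat enolisation of the ring C–H α to the ketone and conjugate addition to the enoate.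

6 to 2 and two molecules of 4 (through 5), and 4 to 3: the acyl–vinyl C–C bonds are cut. A neutral palladium-catalysed acylation is chosen because the ring carbons α to the acyl groups are epimerisable. Retention of the Z geometry is helpful but not essential.

2 to 1: two ester C–O bonds are cut. This differentiates the 1,3- from the 2,4-carboxyl groups and takes all four stereocentres from 1. The forward step must separate the centrosymmetric 1,3-diester from the 1,2-isomer.

## Other disconnections considered

Alternative 1: The cut is the two C(sp3)–C(aryl) bonds at cyclobutane C2 and C4. Forward, diamide A1 and two equivalents of aryl iodide A2 would react under Pd(OAc)2 and AgOAc, each 8-aminoquinoline amide directing palladation of a β-C–H bond on its own face, to give A3.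
- In its favour: the aryl rings arrive complete with the silyl ether in place, and A1 is one amide coupling away from commercial material. Cleavage of both auxiliaries would give 18 itself, about four steps against ten, so on step economy this alternative is clearly the better plan.
- Against it here: the first arylation is cis to its directing amide by mechanism, but the second must go to C4 on the opposite face. Arylation of C4 on the same face as the first aryl group, directed by the same amide, is a real competitor and only sterics decide. The two hindered amides, each with a cis aryl neighbour, must then be cleaved in the presence of aryl silyl ethers.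
- Comparison: on structure A3 and 14 are equivalent cores. On mechanism the alternative makes its bonds at the stereocentres, so the configuration depends on a selectivity, whereas the chosen plan makes bonds one atom away and buys the configuration.

Alternative 2: The cut is the O1–C2 lactone bond of both pyranones. Forward, thermolysis of A6 expels acetone twice and each acylketene is trapped by the enol of its ketone to give A7.
- This is the transformation of step 12 (A6 has the structure of 21, A7 that of 23), so on this reaction the two plans are equal.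
- As a strategy it leaves the cyclobutane to another reaction, most naturally the solid-state [2+2] photodimerisation of A4 to A5 (the structure of 16). That would make the ring, two C–C bonds and all four stereocentres in one step.
- In its favour: about six steps in all against fourteen, no tin or palladium, and nothing epimerisable before the core is complete. On step and atom economy it is the better plan.
- Against it: the head-to-tail outcome rests on crystal packing, which cannot be designed, depends on the polymorph and is awkward to run on scale.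
- Comparison: on structure A5 and 16 are the same compound. On mechanism a topochemical [2+2] would set ring and configuration in one event, but only if the lattice allows it, whereas the chosen plan is independent of packing and runs in solution throughout.

Alternative 3: The cut is one cyclobutane C–C bond on a cis edge, between an ester-bearing and an aryl-bearing carbon, with nitrogen inserted. Forward, pyrrolidine A8 would be N-aminated by the iodonitrene from PhI(OH)OTs and ammonium carbamate; the 1,1-diazene loses N2 and the 1,4-biradical closes to A9.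
- In its favour: such pyrrolidines come in one step from an azomethine ylide cycloaddition, with the aryl oxygen and its silyl group already present. A9 needs neither BBr3 nor a separate silylation and would meet the route at 18 after saponification, so it is better on step count.
- Against it: closure retains the pyrrolidine configuration, so A8 must be 2,5-cis, 2,3-trans, 3,4-cis, 4,5-trans. That is not the usual endo adduct of an (E)-configured dipolarophile but the exo adduct of a (Z)-configured one. The biradical has a benzylic and an α-ester terminus, so bond rotation and β-scission to two alkenes can compete with closure, and electron-rich arenes meet an iodine oxidant. Saponifying A9 would also expose aryl silyl ethers to hydroxide, which the chosen order avoids.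
- Comparison: on structure A9 differs from 14 only in the aryl substituents. On mechanism radical recombination at two stereocentres is less safe for configuration than a pericyclic reaction remote from them. On length the alternative wins.

Key step: step 7

Remark: the target SMILES describes the centrosymmetric, achiral (1α,2α,3β,4β) isomer, so only relative configuration is controlled; an acid chloride that is made and used crude is treated as a non-isolated intermediate of the step that consumes it; where a product takes up two molecules of one numbered reactant (steps 3, 4, 7 and 11), the second molecule is entered under "Reagents that add atoms" as well.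

## Route

Step 1
Reactants: 1 cyclobutane-1,2,3,4-tetracarboxylic 1,2:3,4-dianhydride (cis,trans,cis; both anhydride rings cis-fused, on opposite faces)
Product: 2 (1α,2α,3β,4β)-2,4-bis(methoxycarbonyl)cyclobutane-1,3-dicarboxylic acid (the centrosymmetric 1,3-diester 2,4-diacid)
Conditions: MeOH, reflux; evaporate; crystallise (MeCN or EtOAc)
Reagents that add atoms: methanol, CO
Why: Alcoholysis of a cyclic anhydride opens each ring once to one ester and one acid by acyl substitution, so no ring C–H is touched and the cis,trans,cis configuration is kept; the 1,3- and 1,2-diesters both form, and the centrosymmetric 1,3-isomer is expected to be the less soluble one and to be separable by crystallisation.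

Step 2
Reactants: 3 methyl propiolate
Product: 4 methyl (2Z)-3-(tributylstannyl)prop-2-enoate
Conditions: Bu3SnH, Et3B (cat.), air, toluene, −78 °C → 0 °C; SiO2
Reagents that add atoms: tributyltin hydride, CCCC[SnH](CCCC)CCCC
Why: Radical hydrostannation of a terminal alkyne: the stannyl radical adds to the terminal carbon and hydrogen is delivered anti, so the Z β-stannyl acrylate is the kinetic product at low temperature; E and α isomers are removed by chromatography.

Step 3
Reactants: 2 (1α,2α,3β,4β)-2,4-bis(methoxycarbonyl)cyclobutane-1,3-dicarboxylic acid; 4 methyl (2Z)-3-(tributylstannyl)prop-2-enoate (two molecules)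
Product: 6 dimethyl (1α,2α,3β,4β)-2,4-bis[(2Z)-4-methoxy-4-oxobut-2-enoyl]cyclobutane-1,3-dicarboxylate, via bis(acid chloride) 5 (not isolated)
Conditions: (COCl)2, DMF (cat.), CH2Cl2, 0 °C → rt; evaporate; then 4 (2.4 equiv), PdCl2(MeCN)2 (5 mol %), toluene, 60 °C
Reagents that add atoms: second molecule of 4 (methyl (2Z)-3-(tributylstannyl)prop-2-enoate), CCCC[Sn](CCCC)(CCCC)/C=C\C(=O)OC
Why: Acid chloride formation followed by Stille acylation (acyl chloride with a vinylstannane under palladium catalysis) gives the enone on both arms with retention of the alkene geometry of 4; the medium is neutral and base-free, which protects the ring C–H α to the new ketones, and the ring esters are inert.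

Step 4
Reactants: 6 dimethyl (1α,2α,3β,4β)-2,4-bis[(2Z)-4-methoxy-4-oxobut-2-enoyl]cyclobutane-1,3-dicarboxylate; 7 (methoxymethyl)triphenylphosphonium chloride (two molecules)
Product: 8 dimethyl (1α,2α,3β,4β)-2,4-bis[(3Z)-1,5-dimethoxy-5-oxopenta-1,3-dien-2-yl]cyclobutane-1,3-dicarboxylate (enol ether geometry not defined)
Conditions: 7 (3.0 equiv), KN(SiMe3)2 (2.9 equiv), THF, 0 °C; then 6, −78 °C → 0 °C
Reagents that add atoms: second molecule of 7 ((methoxymethyl)triphenylphosphonium chloride), COC[P+](c1ccccc1)(c1ccccc1)c1ccccc1.[Cl-]
Why: Wittig methoxymethylenation: the non-stabilised ylide adds 1,2 to each ketone and Ph3PO is lost, a reaction that is faster than attack on the esters; the ylide is preformed with a slight deficit of base and the ketone is added cold to hold back enolisation of the ring C–H and conjugate addition, and the enol ether geometry does not matter for step 5.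

Step 5
Reactants: 8 dimethyl (1α,2α,3β,4β)-2,4-bis[(3Z)-1,5-dimethoxy-5-oxopenta-1,3-dien-2-yl]cyclobutane-1,3-dicarboxylate
Product: 9 dimethyl (1α,2α,3β,4β)-2,4-bis(2-oxo-2H-pyran-5-yl)cyclobutane-1,3-dicarboxylate
Conditions: TsOH·H2O (0.2 equiv), H2O (3 equiv), 1,4-dioxane, 80 °C
Reagents that add atoms: water, O
Why: Acid-catalysed enol ether hydrolysis and lactonisation: protonation of the push–pull dienol ether and addition of water unmask the formyl group, whose enol oxygen closes onto the cis ester with loss of methanol to give the conjugated 2-pyranone; because protonation α to the ester makes that bond single for a time, material that has isomerised to E can close as well.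

Step 6
Reactants: 9 dimethyl (1α,2α,3β,4β)-2,4-bis(2-oxo-2H-pyran-5-yl)cyclobutane-1,3-dicarboxylate
Product: 10 dimethyl (1α,2α,3β,4β)-2,4-bis(3-bromo-2-oxo-2H-pyran-5-yl)cyclobutane-1,3-dicarboxylate
Conditions: Br2 (2.2 equiv), CH2Cl2, 0 °C → rt; then Et3N (2.5 equiv), 0 °C
Reagents that add atoms: bromine, BrBr
Why: Electrophilic bromination of a 2-pyranone by addition and dehydrobromination: the dienol-ether character of the ring makes C3 and C5 the nucleophilic positions, and with C5 blocked by the cyclobutane the bromine ends at C3; the ester α-hydrogens are not acidic enough for Et3N.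

Step 7
Reactants: 10 dimethyl (1α,2α,3β,4β)-2,4-bis(3-bromo-2-oxo-2H-pyran-5-yl)cyclobutane-1,3-dicarboxylate; 11 1,1-dimethoxyethene (two molecules)
Product: 14 dimethyl (1α,2α,3β,4β)-2,4-bis(3-bromo-4-methoxyphenyl)cyclobutane-1,3-dicarboxylate (dimethyl 3,3′-dibromo-4,4′-dimethoxy-α-truxillate), via bridged bis-lactone cycloadduct 12 (not isolated), via bis(cyclohexadiene ketal) 13 (not isolated)
Conditions: 11 (10 equiv), K2CO3 (5 mol %), toluene, 110 °C, sealed tube
Reagents that add atoms: second molecule of 11 (1,1-dimethoxyethene), C=C(OC)OC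
Why: This is an inverse-electron-demand Diels–Alder reaction of a 2-pyranone with a ketene acetal, followed by retro-Diels–Alder loss of CO2 and elimination of methanol; the closest known reaction type is the arene annulation of acceptor-substituted 2-pyranones (3-alkoxycarbonyl and bromo derivatives) with 1,1-dialkoxyethenes and enol ethers. The electron-rich CH2 carbon of 11 bonds to C6, the carbon next to the ring oxygen, and the acetal carbon bonds to C3, giving the bridged lactone 12; cycloreversion expels CO2 to give the cyclohexadiene ketal 13, which loses methanol to give the anisole rings of 14. Each benzene ring is closed by an intermolecular suprafacial [4π+2π] cycloaddition that forms the C6–CH2 and C3–C(OMe)2 bonds in one concerted, asynchronous event, so four C–C bonds and two rings are made from one molecule of 10 and two of 11. The only new stereocentres are the bridgeheads of 12, which are transient and vanish on aromatisation. The four cyclobutane centres are never next to a charged or radical site under these neutral thermal conditions and are carried through unchanged. The step needs regioselectivity (methoxy para to the cyclobutane) and full twofold conversion. The first is secured by the polarity of the dienyl lactone, reinforced by the bromine on C3, which makes C3 the terminus that accepts the oxygen-bearing carbon. The second is secured by the bromine lowering the LUMO of an otherwise sluggish 5-alkyl diene, and by an excess of 11 with a trace of K2CO3 to suppress acid-induced oligomerisation of the ketene acetal.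

Step 8
Reactants: 14 dimethyl (1α,2α,3β,4β)-2,4-bis(3-bromo-4-methoxyphenyl)cyclobutane-1,3-dicarboxylate
Product: 15 (1α,2α,3β,4β)-2,4-bis(4-methoxyphenyl)cyclobutane-1,3-dicarboxylic acid (4,4′-dimethoxy-α-truxillic acid)
Conditions: H2 (1 atm), Pd/C (10 wt %), KOH (10 equiv), MeOH–H2O 4:1, rt → 55 °C; then 2 M HCl
Reagents that add atoms: potassium hydroxide, [K+].[OH-]
Why: Catalytic hydrogenolysis of the aryl C–Br bonds (the base takes up HBr) and saponification of the two methyl esters run in the same basic medium; because the aryl-bearing carbons are not acidic, ester epimerisation cannot reach an all-trans isomer, so hydroxide at moderate temperature should leave the configuration intact.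

Step 9
Reactants: 15 (1α,2α,3β,4β)-2,4-bis(4-methoxyphenyl)cyclobutane-1,3-dicarboxylic acid
Product: 16 (1α,2α,3β,4β)-2,4-bis(4-hydroxyphenyl)cyclobutane-1,3-dicarboxylic acid (4,4′-dihydroxy-α-truxillic acid)
Conditions: BBr3 (8 equiv), CH2Cl2, −78 °C → rt; H2O
Reagents that add atoms: none
Why: Lewis-acid cleavage of aryl methyl ethers: boron binds the ether oxygen and bromide removes the methyl group by SN2; it is placed before any methoxypyranone exists, and the carboxylic acids only consume extra reagent and return on hydrolysis.

Step 10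
Reactants: 16 (1α,2α,3β,4β)-2,4-bis(4-hydroxyphenyl)cyclobutane-1,3-dicarboxylic acid
Product: 18 (1α,2α,3β,4β)-2,4-bis[4-(triisopropylsilyloxy)phenyl]cyclobutane-1,3-dicarboxylic acid, via tetrakis(triisopropylsilyl) derivative 17 (not isolated)
Conditions: iPr3SiCl (4.6 equiv), imidazole (9 equiv), DMF, rt; then K2CO3 (3 equiv), MeOH–THF–H2O, 0 °C; 1 M HCl to pH 3
Reagents that add atoms: triisopropylsilyl chloride, CC(C)[Si](Cl)(C(C)C)C(C)C
Why: Silylation of phenols and acids, then selective hydrolysis of the two silyl esters, which are far more labile to mild aqueous base than hindered aryl triisopropylsilyl ethers; the bulky silyl group is chosen because it should survive the enolate, the heat and the carbonate of steps 11 to 13.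

Step 11
Reactants: 18 (1α,2α,3β,4β)-2,4-bis[4-(triisopropylsilyloxy)phenyl]cyclobutane-1,3-dicarboxylic acid; 19 2,2,6-trimethyl-4H-1,3-dioxin-4-one (two molecules)
Product: 21 6,6′-{[(1α,2α,3β,4β)-2,4-bis[4-(triisopropylsilyloxy)phenyl]cyclobutane-1,3-diyl]bis(2-oxoethane-2,1-diyl)}bis(2,2-dimethyl-4H-1,3-dioxin-4-one), via bis(acid chloride) 20 (not isolated)
Conditions: (COCl)2, DMF (cat.), CH2Cl2, 0 °C → rt; evaporate; add to 19 (5 equiv)/LiN(SiMe3)2 (5 equiv), THF, −78 °C; AcOH quench
Reagents that add atoms: second molecule of 19 (2,2,6-trimethyl-4H-1,3-dioxin-4-one), CC1=CC(=O)OC(C)(C)O1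
Why: Vinylogous Claisen-type C-acylation: the lithium dienolate of 19 attacks each of the two acid chloride groups of 20 with its γ-carbon (the former methyl group), so one molecule of 18 takes up two molecules of 19 with loss of two chlorides; the excess dienolate deprotonates the product at the doubly activated CH2, which shields the cyclobutane C–H α to the new ketone from epimerisation.

Step 12
Reactants: 21 6,6′-{[(1α,2α,3β,4β)-2,4-bis[4-(triisopropylsilyloxy)phenyl]cyclobutane-1,3-diyl]bis(2-oxoethane-2,1-diyl)}bis(2,2-dimethyl-4H-1,3-dioxin-4-one)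
Product: 23 6,6′-{(1α,2α,3β,4β)-2,4-bis[4-(triisopropylsilyloxy)phenyl]cyclobutane-1,3-diyl}bis(4-hydroxy-2H-pyran-2-one), via bis(acylketene) 22 (not isolated)
Conditions: toluene, 110 °C
Reagents that add atoms: none
Why: Thermal retro-[4+2] of each dioxinone expels acetone and gives an acylketene, which is captured by the enol oxygen of the neighbouring ketone in a six-membered lactonisation to the 4-hydroxy-2-pyranone; the conditions are neutral.

Step 13
Reactants: 23 6,6′-{(1α,2α,3β,4β)-2,4-bis[4-(triisopropylsilyloxy)phenyl]cyclobutane-1,3-diyl}bis(4-hydroxy-2H-pyran-2-one)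
Product: 24 6,6′-{(1α,2α,3β,4β)-2,4-bis[4-(triisopropylsilyloxy)phenyl]cyclobutane-1,3-diyl}bis(4-methoxy-2H-pyran-2-one)
Conditions: Me2SO4 (2.4 equiv), K2CO3 (3 equiv), acetone, rt → 40 °C
Reagents that add atoms: dimethyl sulfate, COS(=O)(=O)OC
Why: O-Alkylation of the acidic 4-hydroxy-2-pyranone (a vinylogous acid) with a hard methylating agent gives the 4-methoxy-2-pyranone and not the 2-methoxy-4-pyranone; the phenols are silylated, and K2CO3 in dry acetone is too weak to remove the cyclobutane hydrogens.

Step 14
Reactants: 24 6,6′-{(1α,2α,3β,4β)-2,4-bis[4-(triisopropylsilyloxy)phenyl]cyclobutane-1,3-diyl}bis(4-methoxy-2H-pyran-2-one)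
Product: 25 6,6′-[(1α,2α,3β,4β)-2,4-bis(4-hydroxyphenyl)cyclobutane-1,3-diyl]bis(4-methoxy-2H-pyran-2-one) (CNP0273697.2)
Conditions: Bu4NF (2.4 equiv), AcOH (2.6 equiv), THF, 0 °C
Reagents that add atoms: none
Why: Fluoride cleavage of the aryl silyl ethers; buffering with acetic acid keeps the medium from becoming basic enough to open the lactones or to epimerise C1/C3.

## Compound list

1 | cyclobutane-1,2,3,4-tetracarboxylic 1,2:3,4-dianhydride (cis,trans,cis) | O=C1[C@H]2[C@@H]3C(=O)OC(=O)[C@@H]3[C@H]2C(=O)O1 | starting material
2 | (1α,2α,3β,4β)-2,4-bis(methoxycarbonyl)cyclobutane-1,3-dicarboxylic acid | COC(=O)[C@H]1[C@H](C(=O)O)[C@H](C(=O)OC)[C@H]1C(=O)O | intermediate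
3 | methyl propiolate | C#CC(=O)OC | starting material
4 | methyl (2Z)-3-(tributylstannyl)prop-2-enoate | CCCC[Sn](CCCC)(CCCC)/C=C\C(=O)OC | intermediate
5 | dimethyl (1α,2α,3β,4β)-2,4-bis(chlorocarbonyl)cyclobutane-1,3-dicarboxylate | COC(=O)[C@H]1[C@H](C(Cl)=O)[C@H](C(=O)OC)[C@H]1C(Cl)=O | intermediate (not isolated)
6 | dimethyl (1α,2α,3β,4β)-2,4-bis[(2Z)-4-methoxy-4-oxobut-2-enoyl]cyclobutane-1,3-dicarboxylate | COC(=O)[C@H]1[C@H](C(=O)/C=C\C(=O)OC)[C@H](C(=O)OC)[C@H]1C(=O)/C=C\C(=O)OC | intermediate
7 | (methoxymethyl)triphenylphosphonium chloride | COC[P+](c1ccccc1)(c1ccccc1)c1ccccc1.[Cl-] | starting material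
8 | dimethyl (1α,2α,3β,4β)-2,4-bis[(3Z)-1,5-dimethoxy-5-oxopenta-1,3-dien-2-yl]cyclobutane-1,3-dicarboxylate (enol ether geometry not defined) | COC(=O)[C@H]1[C@H](C(=COC)/C=C\C(=O)OC)[C@H](C(=O)OC)[C@H]1C(=COC)/C=C\C(=O)OC | intermediate
9 | dimethyl (1α,2α,3β,4β)-2,4-bis(2-oxo-2H-pyran-5-yl)cyclobutane-1,3-dicarboxylate | COC(=O)[C@H]1[C@H](c2ccc(=O)oc2)[C@H](C(=O)OC)[C@H]1c1ccc(=O)oc1 | intermediate
10 | dimethyl (1α,2α,3β,4β)-2,4-bis(3-bromo-2-oxo-2H-pyran-5-yl)cyclobutane-1,3-dicarboxylate | COC(=O)[C@H]1[C@H](c2cc(Br)c(=O)oc2)[C@H](C(=O)OC)[C@H]1c1cc(Br)c(=O)oc1 | intermediate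
11 | 1,1-dimethoxyethene | C=C(OC)OC | starting material
12 | dimethyl (1α,2α,3β,4β)-2,4-bis(4-bromo-5,5-dimethoxy-3-oxo-2-oxabicyclo[2.2.2]oct-7-en-7-yl)cyclobutane-1,3-dicarboxylate (bridgehead configuration not defined, transient) | COC(=O)[C@H]1[C@H](C2=CC3(Br)C(=O)OC2CC3(OC)OC)[C@H](C(=O)OC)[C@H]1C4=CC5(Br)C(=O)OC4CC5(OC)OC | intermediate (not isolated)
13 | dimethyl (1α,2α,3β,4β)-2,4-bis(5-bromo-4,4-dimethoxycyclohexa-1,5-dien-1-yl)cyclobutane-1,3-dicarboxylate | COC(=O)[C@H]1[C@H](C2=CCC(OC)(OC)C(Br)=C2)[C@H](C(=O)OC)[C@H]1C3=CCC(OC)(OC)C(Br)=C3 | intermediate (not isolated)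
14 | dimethyl (1α,2α,3β,4β)-2,4-bis(3-bromo-4-methoxyphenyl)cyclobutane-1,3-dicarboxylate | COC(=O)[C@H]1[C@H](c2ccc(OC)c(Br)c2)[C@H](C(=O)OC)[C@H]1c1ccc(OC)c(Br)c1 | intermediate
15 | (1α,2α,3β,4β)-2,4-bis(4-methoxyphenyl)cyclobutane-1,3-dicarboxylic acid | OC(=O)[C@H]1[C@H](c2ccc(OC)cc2)[C@H](C(=O)O)[C@H]1c1ccc(OC)cc1 | intermediate
16 | (1α,2α,3β,4β)-2,4-bis(4-hydroxyphenyl)cyclobutane-1,3-dicarboxylic acid | OC(=O)[C@H]1[C@H](c2ccc(O)cc2)[C@H](C(=O)O)[C@H]1c1ccc(O)cc1 | intermediate
17 | bis(triisopropylsilyl) (1α,2α,3β,4β)-2,4-bis[4-(triisopropylsilyloxy)phenyl]cyclobutane-1,3-dicarboxylate | CC(C)[Si](OC(=O)[C@H]1[C@H](c2ccc(O[Si](C(C)C)(C(C)C)C(C)C)cc2)[C@H](C(=O)O[Si](C(C)C)(C(C)C)C(C)C)[C@H]1c1ccc(O[Si](C(C)C)(C(C)C)C(C)C)cc1)(C(C)C)C(C)C | intermediate (not isolated)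
18 | (1α,2α,3β,4β)-2,4-bis[4-(triisopropylsilyloxy)phenyl]cyclobutane-1,3-dicarboxylic acid | OC(=O)[C@H]1[C@H](c2ccc(O[Si](C(C)C)(C(C)C)C(C)C)cc2)[C@H](C(=O)O)[C@H]1c1ccc(O[Si](C(C)C)(C(C)C)C(C)C)cc1 | intermediate
19 | 2,2,6-trimethyl-4H-1,3-dioxin-4-one | CC1=CC(=O)OC(C)(C)O1 | starting material
20 | (1α,2α,3β,4β)-2,4-bis[4-(triisopropylsilyloxy)phenyl]cyclobutane-1,3-dicarbonyl dichloride | ClC(=O)[C@H]1[C@H](c2ccc(O[Si](C(C)C)(C(C)C)C(C)C)cc2)[C@H](C(Cl)=O)[C@H]1c1ccc(O[Si](C(C)C)(C(C)C)C(C)C)cc1 | intermediate (not isolated)
21 | 6,6′-{[(1α,2α,3β,4β)-2,4-bis[4-(triisopropylsilyloxy)phenyl]cyclobutane-1,3-diyl]bis(2-oxoethane-2,1-diyl)}bis(2,2-dimethyl-4H-1,3-dioxin-4-one) | CC1(C)OC(=O)C=C(CC(=O)[C@H]2[C@H](c3ccc(O[Si](C(C)C)(C(C)C)C(C)C)cc3)[C@H](C(=O)CC3=CC(=O)OC(C)(C)O3)[C@H]2c2ccc(O[Si](C(C)C)(C(C)C)C(C)C)cc2)O1 | intermediate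
22 | 5,5′-{(1α,2α,3β,4β)-2,4-bis[4-(triisopropylsilyloxy)phenyl]cyclobutane-1,3-diyl}bis(pent-1-ene-1,3,5-trione) | O=C=CC(=O)CC(=O)[C@H]1[C@H](c2ccc(O[Si](C(C)C)(C(C)C)C(C)C)cc2)[C@H](C(=O)CC(=O)C=C=O)[C@H]1c1ccc(O[Si](C(C)C)(C(C)C)C(C)C)cc1 | intermediate (not isolated)
23 | 6,6′-{(1α,2α,3β,4β)-2,4-bis[4-(triisopropylsilyloxy)phenyl]cyclobutane-1,3-diyl}bis(4-hydroxy-2H-pyran-2-one) | Oc1cc(=O)oc([C@H]2[C@H](c3ccc(O[Si](C(C)C)(C(C)C)C(C)C)cc3)[C@H](c3cc(O)cc(=O)o3)[C@H]2c2ccc(O[Si](C(C)C)(C(C)C)C(C)C)cc2)c1 | intermediate
24 | 6,6′-{(1α,2α,3β,4β)-2,4-bis[4-(triisopropylsilyloxy)phenyl]cyclobutane-1,3-diyl}bis(4-methoxy-2H-pyran-2-one) | COc1cc(=O)oc([C@H]2[C@H](c3ccc(O[Si](C(C)C)(C(C)C)C(C)C)cc3)[C@H](c3cc(OC)cc(=O)o3)[C@H]2c2ccc(O[Si](C(C)C)(C(C)C)C(C)C)cc2)c1 | intermediate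
25 | 6,6′-[(1α,2α,3β,4β)-2,4-bis(4-hydroxyphenyl)cyclobutane-1,3-diyl]bis(4-methoxy-2H-pyran-2-one) | COc1cc(=O)oc([C@H]2[C@H](c3ccc(O)cc3)[C@H](c3cc(OC)cc(=O)o3)[C@H]2c2ccc(O)cc2)c1 | target

## Step count and least certain steps

Total: 14 steps. Longest linear sequence: 13 steps (steps 1 and 3 to 14); step 2 is a one-step side branch.

Step 7 (key step). The most likely failure is incomplete twofold cycloaddition. The ketene acetal may be consumed by oligomerisation, or by conjugate addition at C6 with ring opening, faster than it cycloadds to a diene that still carries a donor alkyl group at C5, and the ketal stage may not lose methanol cleanly. The fallback sets out from 10 and replaces the alkene partner by an alkyne, ethoxyacetylene (toluene, 85 °C, sealed tube). Its cycloadduct can only lose CO2 and so gives the aryl ether directly, dimethyl (1α,2α,3β,4β)-2,4-bis(3-bromo-4-ethoxyphenyl)cyclobutane-1,3-dicarboxylate F1. Hydrogenolysis and saponification under the conditions of step 8 would give 4,4′-diethoxy-α-truxillic acid F2, and BBr3 as in step 9 brings the material back to the route at 16.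

Step 4. The most likely failure is loss of configuration by enolisation of the ring C–H that is α to the ketone and flanked by ester-bearing carbons; before the aryl rings exist an all-trans isomer is within reach. Conjugate addition of the ylide to the 4-oxo-enoate is the second danger. The fallback sets out from 2 (through 5 as in step 3) and removes the Michael acceptor. Negishi acylation with (3-tert-butoxy-3-oxopropyl)zinc bromide (Pd(PPh3)4, THF, 0 °C → rt) would give dimethyl (1α,2α,3β,4β)-2,4-bis(4-tert-butoxy-4-oxobutanoyl)cyclobutane-1,3-dicarboxylate F3. The same Wittig reagent would then give dimethyl (1α,2α,3β,4β)-2,4-bis(5-tert-butoxy-1-methoxy-5-oxopent-1-en-2-yl)cyclobutane-1,3-dicarboxylate F4. TsOH·H2O (cat.) in toluene at 90 °C would close the enol lactones with loss of 2-methylpropene and methanol to dimethyl (1α,2α,3β,4β)-2,4-bis(2-oxo-3,4-dihydro-2H-pyran-5-yl)cyclobutane-1,3-dicarboxylate F5. Dehydrogenation with DDQ in 1,4-dioxane at 90 °C comes back to the route at 9.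

Step 6. The most likely failure is addition of bromine across C5=C6 without re-aromatisation, since C5 carries no hydrogen, together with over-bromination. The fallback sets out from 9 and gives up the halogen activation in favour of physical activation. Compound 9 and 11 are heated neat at 150 °C in a sealed tube, or compressed to 10–12 kbar, to give dimethyl 4,4′-dimethoxy-α-truxillate F6. Saponification with KOH in MeOH–H2O (step 8 without hydrogen) comes back to the route at 15.

Step 11. The most likely failures are dehydrochlorination of the acid chloride to a ketene by the basic dienolate, which would epimerise C1/C3, and O- or α-acylation of the dienolate with incomplete twofold reaction. The fallback sets out from 18 (through 20) and uses a neutral silyl dienol ether in place of a lithium dienolate. 1-Methoxy-1,3-bis(trimethylsilyloxy)buta-1,3-diene (CH2Cl2, −78 °C → rt, aqueous work-up) would give dimethyl 5,5′-{(1α,2α,3β,4β)-2,4-bis[4-(triisopropylsilyloxy)phenyl]cyclobutane-1,3-diyl}bis(3,5-dioxopentanoate) F7. Lactonisation with DBU in toluene at 80 °C comes back to the route at 23.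

## Further compounds

F1 | step 7 | dimethyl (1α,2α,3β,4β)-2,4-bis(3-bromo-4-ethoxyphenyl)cyclobutane-1,3-dicarboxylate | COC(=O)[C@H]1[C@H](c2ccc(OCC)c(Br)c2)[C@H](C(=O)OC)[C@H]1c1ccc(OCC)c(Br)c1
F2 | step 7 | (1α,2α,3β,4β)-2,4-bis(4-ethoxyphenyl)cyclobutane-1,3-dicarboxylic acid | OC(=O)[C@H]1[C@H](c2ccc(OCC)cc2)[C@H](C(=O)O)[C@H]1c1ccc(OCC)cc1
F3 | step 4 | dimethyl (1α,2α,3β,4β)-2,4-bis(4-tert-butoxy-4-oxobutanoyl)cyclobutane-1,3-dicarboxylate | COC(=O)[C@H]1[C@H](C(=O)CCC(=O)OC(C)(C)C)[C@H](C(=O)OC)[C@H]1C(=O)CCC(=O)OC(C)(C)C
F4 | step 4 | dimethyl (1α,2α,3β,4β)-2,4-bis(5-tert-butoxy-1-methoxy-5-oxopent-1-en-2-yl)cyclobutane-1,3-dicarboxylate | COC(=O)[C@H]1[C@H](C(=COC)CCC(=O)OC(C)(C)C)[C@H](C(=O)OC)[C@H]1C(=COC)CCC(=O)OC(C)(C)C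
F5 | step 4 | dimethyl (1α,2α,3β,4β)-2,4-bis(2-oxo-3,4-dihydro-2H-pyran-5-yl)cyclobutane-1,3-dicarboxylate | COC(=O)[C@H]1[C@H](C2=COC(=O)CC2)[C@H](C(=O)OC)[C@H]1C3=COC(=O)CC3
F6 | step 6 | dimethyl (1α,2α,3β,4β)-2,4-bis(4-methoxyphenyl)cyclobutane-1,3-dicarboxylate | COC(=O)[C@H]1[C@H](c2ccc(OC)cc2)[C@H](C(=O)OC)[C@H]1c1ccc(OC)cc1
F7 | step 11 | dimethyl 5,5′-{(1α,2α,3β,4β)-2,4-bis[4-(triisopropylsilyloxy)phenyl]cyclobutane-1,3-diyl}bis(3,5-dioxopentanoate) | COC(=O)CC(=O)CC(=O)[C@H]1[C@H](c2ccc(O[Si](C(C)C)(C(C)C)C(C)C)cc2)[C@H](C(=O)CC(=O)CC(=O)OC)[C@H]1c1ccc(O[Si](C(C)C)(C(C)C)C(C)C)cc1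
A1 | alternative 1 | trans-N,N′-di(quinolin-8-yl)cyclobutane-1,3-dicarboxamide | O=C(Nc1cccc2cccnc12)[C@H]1C[C@H](C(=O)Nc2cccc3cccnc23)C1
A2 | alternative 1 | (4-iodophenoxy)triisopropylsilane | CC(C)[Si](Oc1ccc(I)cc1)(C(C)C)C(C)C
A3 | alternative 1 | N,N′-di(quinolin-8-yl)-(1α,2α,3β,4β)-2,4-bis[4-(triisopropylsilyloxy)phenyl]cyclobutane-1,3-dicarboxamide | O=C(Nc1cccc2cccnc12)[C@H]3[C@H](c4ccc(O[Si](C(C)C)(C(C)C)C(C)C)cc4)[C@H](C(=O)Nc5cccc6cccnc56)[C@H]3c7ccc(O[Si](C(C)C)(C(C)C)C(C)C)cc7
A4 | alternative 2 | (E)-3-(4-hydroxyphenyl)prop-2-enoic acid (p-coumaric acid) | OC(=O)/C=C/c1ccc(O)cc1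
A5 | alternative 2 | (1α,2α,3β,4β)-2,4-bis(4-hydroxyphenyl)cyclobutane-1,3-dicarboxylic acid (same structure as 16) | OC(=O)[C@H]1[C@H](c2ccc(O)cc2)[C@H](C(=O)O)[C@H]1c1ccc(O)cc1
A6 | alternative 2 | 6,6′-{[(1α,2α,3β,4β)-2,4-bis[4-(triisopropylsilyloxy)phenyl]cyclobutane-1,3-diyl]bis(2-oxoethane-2,1-diyl)}bis(2,2-dimethyl-4H-1,3-dioxin-4-one) (same structure as 21) | CC1(C)OC(=O)C=C(CC(=O)[C@H]2[C@H](c3ccc(O[Si](C(C)C)(C(C)C)C(C)C)cc3)[C@H](C(=O)CC3=CC(=O)OC(C)(C)O3)[C@H]2c2ccc(O[Si](C(C)C)(C(C)C)C(C)C)cc2)O1
A7 | alternative 2 | 6,6′-{(1α,2α,3β,4β)-2,4-bis[4-(triisopropylsilyloxy)phenyl]cyclobutane-1,3-diyl}bis(4-hydroxy-2H-pyran-2-one) (same structure as 23) | Oc1cc(=O)oc([C@H]2[C@H](c3ccc(O[Si](C(C)C)(C(C)C)C(C)C)cc3)[C@H](c3cc(O)cc(=O)o3)[C@H]2c2ccc(O[Si](C(C)C)(C(C)C)C(C)C)cc2)c1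
A8 | alternative 3 | dimethyl 3,5-bis[4-(triisopropylsilyloxy)phenyl]pyrrolidine-2,4-dicarboxylate (2,5-cis, 2,3-trans, 3,4-cis, 4,5-trans; racemic) | N1[C@@H](C(=O)OC)[C@H](c2ccc(O[Si](C(C)C)(C(C)C)C(C)C)cc2)[C@H](C(=O)OC)[C@H]1c1ccc(O[Si](C(C)C)(C(C)C)C(C)C)cc1
A9 | alternative 3 | dimethyl (1α,2α,3β,4β)-2,4-bis[4-(triisopropylsilyloxy)phenyl]cyclobutane-1,3-dicarboxylate | COC(=O)[C@H]1[C@H](c2ccc(O[Si](C(C)C)(C(C)C)C(C)C)cc2)[C@H](C(=O)OC)[C@H]1c1ccc(O[Si](C(C)C)(C(C)C)C(C)C)cc1
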